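**Plan**

1. The target is a 2-methoxy-6-alkyl-1,4-benzoquinone (ring: C1 carbonyl between C2–OMe and C6–alkyl, C3–H, C4 carbonyl, C5–H) with a (CH2)14CO2H chain on C6.
2. Retrosynthesis: the C1 oxygen is removed first (para-oxidation of a phenol), the acid and the C4 phenol are masked, and the ring is then cut at C2–C3 and C4–C5 into a 3-alkylcyclobutenone (C5, C6, C1, C2) and a siloxyacetylene (C3, C4).
3. The enabling feature is the resorcinol-type pattern of the ring: oxygen on C2 and C4 flanking C3–H, with the chain on C6 meta to both. A vinylketene/ynol ether benzannulation gives exactly this pattern, with the two oxygens born different (free OH on C2, OSi(iPr)3 on C4).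
4. Forward: the chain is present from the start (ω-alkynoate), the cyclobutenone comes from a dichloroketene [2+2] cycloaddition and dechlorination, the only ring arises in step 6, then O-methylation at C2, unmasking of C4–OH and CO2H, and oxidation at C1.
5. Stereochemistry: the target is achiral and has no stereocentre to set.

Key step: step 6

Assumption: heptadec-16-ynoic acid (an ω-alkynyl fatty acid sold as a click probe) is taken as purchasable; it is carried as its methyl ester because the free acid would quench the zinc and lithium reagents.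

**Step 1**
Reactants: 1 heptadec-16-ynoic acid
Product: 2 methyl heptadec-16-ynoate
Conditions: MeOH, H2SO4 (cat.), reflux
Reagents that add atoms: methanol, CO
Why: Fischer esterification turns the acid into a methyl ester that is inert to the zinc and ketene chemistry of steps 2, 3 and 6 and is removed together with the silyl ether in step 8.

**Step 2**
Reactants: 2 methyl heptadec-16-ynoate
Product: 3 methyl 15-(4,4-dichloro-3-oxocyclobut-1-en-1-yl)pentadecanoate
Conditions: Cl3CCOCl, Zn–Cu couple, Et2O/DME, rt
Reagents that add atoms: trichloroacetyl chloride, ClC(Cl)(Cl)C(Cl)=O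
Why: Dichloroketene, formed in the flask by zinc dechlorination of trichloroacetyl chloride, should add to the terminal alkyne in a thermal [2+2] cycloaddition with the ketene carbonyl carbon bonding to the unsubstituted alkyne carbon, the standard entry to 3-alkyl-4,4-dichlorocyclobutenones.

**Step 3**
Reactants: 3 methyl 15-(4,4-dichloro-3-oxocyclobut-1-en-1-yl)pentadecanoate
Product: 4 methyl 15-(3-oxocyclobut-1-en-1-yl)pentadecanoate
Conditions: Zn dust, AcOH, TMEDA, EtOH, 0 °C to rt
Reagents that add atoms: none
Why: Zinc in buffered acetic acid should remove both chlorines alpha to the ketone through zinc enolates (reductive dehalogenation of an alpha-halo ketone), leaving the strained enone and the ester untouched at low temperature.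

**Step 4**
Reactants: 5 ethynyltrimethylsilane
Product: 8 [(trimethylsilyl)ethynyloxy]triisopropylsilane, via lithium acetylide 6 (not isolated), via lithium ynolate 7 (not isolated)
Conditions: nBuLi, THF, −78 °C; LiOOtBu (from tBuOOH and LiN(SiMe3)2), −78 to 0 °C; TIPSOTf, −78 to 0 °C
Reagents that add atoms: tert-butyl hydroperoxide, CC(C)(C)OO; triisopropylsilyl triflate, CC(C)[Si](OS(=O)(=O)C(F)(F)F)(C(C)C)C(C)C
Why: The lithium acetylide attacks the peroxide oxygen of LiOOtBu to give ynolate 7 (oxidation of an acetylide to an ynolate), and the hard, bulky silyl triflate should then silylate the ambident ynolate on oxygen (ynolate O-silylation, the usual way to triisopropylsiloxyalkynes).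

**Step 5**
Reactants: 8 [(trimethylsilyl)ethynyloxy]triisopropylsilane
Product: 9 (ethynyloxy)triisopropylsilane
Conditions: K2CO3 (cat.), MeOH, 0 °C
Reagents that add atoms: none
Why: Methoxide-mediated protodesilylation of an alkynylsilane: the unhindered C–SiMe3 bond on the sp carbon should be cleaved far faster than the hindered O–Si(iPr)3 bond, freeing the terminal siloxyalkyne.

**Step 6**
Reactants: 4 methyl 15-(3-oxocyclobut-1-en-1-yl)pentadecanoate; 9 (ethynyloxy)triisopropylsilane
Product: 14 methyl 15-[3-hydroxy-5-(triisopropylsilyloxy)phenyl]pentadecanoate, via vinylketene 10 (not isolated), via cyclobutenone adduct 11 (not isolated), via dienylketene 12 (not isolated), via cyclohexadienone 13 (not isolated)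
Conditions: toluene, 80 °C, sealed tube, then 110 °C
Reagents that add atoms: none
Why: Heating opens cyclobutenone 4 by 4π-electrocyclic ring opening to vinylketene 10, whose ketene C=C takes up the electron-rich siloxyalkyne 9 in a [2+2] cycloaddition to give 11; a second 4π ring opening leads to dienylketene 12, and thermal 6π-electrocyclisation to dienone 13 followed by tautomerisation gives phenol 14, so that two new ring bonds (carbonyl carbon of 4 to the CH of 9, and C2 of 4 to the siloxy carbon of 9) result in one operation. The closest known reaction type is the Danheiser benzannulation of cyclobutenones with trialkylsiloxyalkynes, used to make mono-silylated resorcinols. The only ring of the target, the six-membered carbocycle, is closed by the disrotatory 6π-electrocyclisation of 12 between the ketene carbon and the terminal CH2 (the four-membered ring of 11 is transient and closed by the [2+2] step). No stereocentre is created, the single sp3 centre of 11 being lost on ring opening. The step needs regioselectivity, secured by the polarisation of the partners (the nucleophilic unsubstituted carbon of 9 attacks the ketene carbonyl carbon, placing the siloxy group meta to the new OH and the chain meta to both oxygens), and differentiation of the two oxygens, secured because one arrives as the ketone of 4 (free OH) and the other as OSi(iPr)3. An excess of 9 in dilute solution should keep 14 from being acylated by 10.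

**Step 7**
Reactants: 14 methyl 15-[3-hydroxy-5-(triisopropylsilyloxy)phenyl]pentadecanoate
Product: 15 methyl 15-[3-methoxy-5-(triisopropylsilyloxy)phenyl]pentadecanoate
Conditions: MeI, K2CO3, acetone, 40 °C
Reagents that add atoms: iodomethane, CI
Why: Williamson O-methylation of the only free phenol under mild carbonate conditions fixes the methoxy group on the carbon that came from the cyclobutenone carbonyl, while the aryl silyl ether and the ester should survive.

**Step 8**
Reactants: 15 methyl 15-[3-methoxy-5-(triisopropylsilyloxy)phenyl]pentadecanoate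
Product: 16 15-(3-hydroxy-5-methoxyphenyl)pentadecanoic acid
Conditions: NaOH, H2O/MeOH/THF, 50 °C; then HCl (aq)
Reagents that add atoms: sodium hydroxide, [Na+].[OH-]
Why: Hydroxide should cleave the aryl silyl ether (attack at silicon, phenoxide as leaving group) and saponify the methyl ester in one operation, so that the phenol para to the carbon to be oxidised and the free acid are in place before the base-sensitive methoxyquinone exists.

**Step 9**
Reactants: 16 15-(3-hydroxy-5-methoxyphenyl)pentadecanoic acid
Product: 17 15-(5-methoxy-3,6-dioxocyclohexa-1,4-dien-1-yl)pentadecanoic acid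
Conditions: Fremy's salt (KSO3)2NO, KH2PO4 buffer, H2O/acetone, rt
Reagents that add atoms: Fremy's salt (dipotassium nitrosodisulfonate), [K+].[K+].[O-]S(=O)(=O)N([O])S(=O)(=O)[O-]
Why: Teuber oxidation: the nitrosodisulfonate radical abstracts the phenolic hydrogen, a second equivalent couples at the free para carbon between the methoxy and alkyl groups, and loss of imidodisulfonate should give the 2-methoxy-6-alkyl-1,4-benzoquinone, the para position being open and activated by the ortho methoxy group.

**Compound list**

1 | heptadec-16-ynoic acid | C#CCCCCCCCCCCCCCCC(=O)O | starting material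
2 | methyl heptadec-16-ynoate | C#CCCCCCCCCCCCCCCC(=O)OC | intermediate
3 | methyl 15-(4,4-dichloro-3-oxocyclobut-1-en-1-yl)pentadecanoate | O=C1C=C(CCCCCCCCCCCCCCC(=O)OC)C1(Cl)Cl | intermediate
4 | methyl 15-(3-oxocyclobut-1-en-1-yl)pentadecanoate | O=C1C=C(CCCCCCCCCCCCCCC(=O)OC)C1 | intermediate
5 | ethynyltrimethylsilane | C#C[Si](C)(C)C | starting material
6 | lithium (trimethylsilyl)acetylide | [Li+].[C-]#C[Si](C)(C)C | intermediate (not isolated)
7 | lithium 2-(trimethylsilyl)ethynolate | [Li+].[O-]C#C[Si](C)(C)C | intermediate (not isolated)
8 | [(trimethylsilyl)ethynyloxy]triisopropylsilane | C[Si](C)(C)C#CO[Si](C(C)C)(C(C)C)C(C)C | intermediate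
9 | (ethynyloxy)triisopropylsilane | C#CO[Si](C(C)C)(C(C)C)C(C)C | intermediate
10 | vinylketene: methyl 16-methylidene-18-oxooctadec-17-enoate | C=C(CCCCCCCCCCCCCCC(=O)OC)C=C=O | intermediate (not isolated)
11 | cyclobutenone adduct: methyl 16-[4-oxo-2-(triisopropylsilyloxy)cyclobut-2-en-1-yl]heptadec-16-enoate (racemic, transient) | C=C(CCCCCCCCCCCCCCC(=O)OC)C1C(=O)C=C1O[Si](C(C)C)(C(C)C)C(C)C | intermediate (not isolated)
12 | dienylketene: methyl 16-methylidene-20-oxo-18-(triisopropylsilyloxy)icosa-17,19-dienoate, ketene and vinyl groups cis on the central C=C | O=C=C/C(O[Si](C(C)C)(C(C)C)C(C)C)=C\C(=C)CCCCCCCCCCCCCCC(=O)OC | intermediate (not isolated)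
13 | cyclohexadienone: methyl 15-[5-oxo-3-(triisopropylsilyloxy)cyclohexa-1,3-dien-1-yl]pentadecanoate | O=C1C=C(O[Si](C(C)C)(C(C)C)C(C)C)C=C(CCCCCCCCCCCCCCC(=O)OC)C1 | intermediate (not isolated)
14 | methyl 15-[3-hydroxy-5-(triisopropylsilyloxy)phenyl]pentadecanoate | Oc1cc(O[Si](C(C)C)(C(C)C)C(C)C)cc(CCCCCCCCCCCCCCC(=O)OC)c1 | intermediate
15 | methyl 15-[3-methoxy-5-(triisopropylsilyloxy)phenyl]pentadecanoate | COc1cc(O[Si](C(C)C)(C(C)C)C(C)C)cc(CCCCCCCCCCCCCCC(=O)OC)c1 | intermediate
16 | 15-(3-hydroxy-5-methoxyphenyl)pentadecanoic acid | COc1cc(O)cc(CCCCCCCCCCCCCCC(=O)O)c1 | intermediate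
17 | 15-(5-methoxy-3,6-dioxocyclohexa-1,4-dien-1-yl)pentadecanoic acid | COC1=CC(=O)C=C(CCCCCCCCCCCCCCC(=O)O)C1=O | target

**Step count**

Total steps: 9. Longest linear sequence: 7 (steps 1, 2, 3, 6, 7, 8, 9); steps 4 and 5 make the two-carbon partner.

**Steps most likely to fail**

Step 4. What may go wrong: silylation of the ambident, silicon-substituted ynolate at carbon (leading to a bis-silylketene) in place of oxygen, or over-oxidation of the acetylide by the peroxide. Fallback (sets out from 4, comes back at 16): the silyl ynol ether is replaced by an alkyl ynol ether whose C–O bond exists before the triple bond is made. Isopropanol, KH and trichloroethylene in THF should give (E)-1,2-dichlorovinyl isopropyl ether F1. With nBuLi at −78 °C this should give lithium isopropoxyacetylide F2 and, after a methanol quench, isopropoxyacetylene F3. Heating 4 with F3 in toluene at 80 °C, below the temperature at which an isopropyl ynol ether is expected to lose propene, should run the same pericyclic cascade through 10, the isopropoxy cyclobutenone adduct F4, the isopropoxy dienylketene F5 and the isopropoxy cyclohexadienone F6 to methyl 15-(3-hydroxy-5-isopropoxyphenyl)pentadecanoate F7. Methylation (MeI, K2CO3, acetone) should give methyl 15-(3-isopropoxy-5-methoxyphenyl)pentadecanoate F8, and saponification (NaOH, aqueous MeOH) should give 15-(3-isopropoxy-5-methoxyphenyl)pentadecanoic acid F9. BCl3 in CH2Cl2 at −78 to 0 °C should then cleave the secondary alkyl aryl ether in preference to the methyl ether to give 16.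

Step 6. What may go wrong: 1,3-shift of silicon from oxygen to carbon in the terminal siloxyalkyne (silylketene formation) before it is captured, acylation of the product phenol by the vinylketene, or stalling at the cyclobutenone adduct. Fallback (sets out from 4 and 8, comes back at 14): the C-silylated alkyne 8 is used as the two-carbon partner, the SiMe3 group serving as a traceless block of the alkyne terminus. Heating 4 with 8 in toluene (80 to 110 °C) should lead through 10, the C-silylated cyclobutenone adduct F10, the C-silylated dienylketene F11 and the C-silylated cyclohexadienone F12 to methyl 15-[3-hydroxy-4-(trimethylsilyl)-5-(triisopropylsilyloxy)phenyl]pentadecanoate F13. Brief treatment with CF3CO2H in CH2Cl2 at 0 °C should remove the aryl SiMe3 group by ipso-protonation between the two oxygens and give 14.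

Step 9. What may go wrong: aggregation of the amphiphilic carboxylate in the aqueous oxidant with incomplete conversion, and further oxidation of the electron-rich quinone on long exposure. Fallback (sets out from 15, comes back at 17): the oxidation is done on the neutral ester in homogeneous organic solution and the acid is unmasked last under neutral conditions. Bu4NF in THF should give methyl 15-(3-hydroxy-5-methoxyphenyl)pentadecanoate F14. O2 with Co(salen) in DMF should give methyl 15-(5-methoxy-3,6-dioxocyclohexa-1,4-dien-1-yl)pentadecanoate F15. Lipase-mediated hydrolysis (Candida antarctica lipase B, phosphate buffer pH 7, acetone co-solvent) should give 17.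

**Further compounds**

F1 | step 4 | (E)-1,2-dichlorovinyl isopropyl ether | CC(C)O/C(Cl)=C\Cl
F2 | step 4 | lithium isopropoxyacetylide | [Li+].[C-]#COC(C)C
F3 | step 4 | isopropoxyacetylene | C#COC(C)C
F4 | step 4 | isopropoxy cyclobutenone adduct: methyl 16-(4-oxo-2-isopropoxycyclobut-2-en-1-yl)heptadec-16-enoate | C=C(CCCCCCCCCCCCCCC(=O)OC)C1C(=O)C=C1OC(C)C
F5 | step 4 | isopropoxy dienylketene: methyl 16-methylidene-20-oxo-18-isopropoxyicosa-17,19-dienoate | O=C=C/C(OC(C)C)=C\C(=C)CCCCCCCCCCCCCCC(=O)OC
F6 | step 4 | isopropoxy cyclohexadienone: methyl 15-(5-oxo-3-isopropoxycyclohexa-1,3-dien-1-yl)pentadecanoate | O=C1C=C(OC(C)C)C=C(CCCCCCCCCCCCCCC(=O)OC)C1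
F7 | step 4 | methyl 15-(3-hydroxy-5-isopropoxyphenyl)pentadecanoate | Oc1cc(OC(C)C)cc(CCCCCCCCCCCCCCC(=O)OC)c1
F8 | step 4 | methyl 15-(3-isopropoxy-5-methoxyphenyl)pentadecanoate | COc1cc(OC(C)C)cc(CCCCCCCCCCCCCCC(=O)OC)c1
F9 | step 4 | 15-(3-isopropoxy-5-methoxyphenyl)pentadecanoic acid | COc1cc(OC(C)C)cc(CCCCCCCCCCCCCCC(=O)O)c1
F10 | step 6 | C-silylated cyclobutenone adduct: methyl 16-[4-oxo-3-(trimethylsilyl)-2-(triisopropylsilyloxy)cyclobut-2-en-1-yl]heptadec-16-enoate | C=C(CCCCCCCCCCCCCCC(=O)OC)C1C(=O)C([Si](C)(C)C)=C1O[Si](C(C)C)(C(C)C)C(C)C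
F11 | step 6 | C-silylated dienylketene: methyl 16-methylidene-20-oxo-19-(trimethylsilyl)-18-(triisopropylsilyloxy)icosa-17,19-dienoate | O=C=C([Si](C)(C)C)/C(O[Si](C(C)C)(C(C)C)C(C)C)=C\C(=C)CCCCCCCCCCCCCCC(=O)OC
F12 | step 6 | C-silylated cyclohexadienone: methyl 15-[5-oxo-4-(trimethylsilyl)-3-(triisopropylsilyloxy)cyclohexa-1,3-dien-1-yl]pentadecanoate | O=C1C([Si](C)(C)C)=C(O[Si](C(C)C)(C(C)C)C(C)C)C=C(CCCCCCCCCCCCCCC(=O)OC)C1
F13 | step 6 | methyl 15-[3-hydroxy-4-(trimethylsilyl)-5-(triisopropylsilyloxy)phenyl]pentadecanoate | Oc1cc(CCCCCCCCCCCCCCC(=O)OC)cc(O[Si](C(C)C)(C(C)C)C(C)C)c1[Si](C)(C)C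
F14 | step 9 | methyl 15-(3-hydroxy-5-methoxyphenyl)pentadecanoate | COc1cc(O)cc(CCCCCCCCCCCCCCC(=O)OC)c1
F15 | step 9 | methyl 15-(5-methoxy-3,6-dioxocyclohexa-1,4-dien-1-yl)pentadecanoate | COC1=CC(=O)C=C(CCCCCCCCCCCCCCC(=O)OC)C1=O
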